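Which of four flasks, charged alike and held at four temperatures, holds the most target after 20 h? Ask first what each end state must be, then how far each flask has travelled towards it.

| flask | starting material | coupling partner | second substrate | third substrate | temperature | remark | time |
|---|---|---|---|---|---|---|---|
| birch | 7.5 mM | 18 mM | 15 mM | 7.5 mM | 15 °C | run made earlier |  |
| amber | 15 mM | 18.0 mM | 15.0 mM | 7.50 mM | 15 °C |  | 20 h |
| green | 15 mM | 18.0 mM | 15.0 mM | 7.50 mM | 30 °C |  | 20 h |
| blue | 15 mM | 18.0 mM | 15.0 mM | 7.50 mM | −15 °C |  | 20 h |
| red | 15 mM | 18.0 mM | 15.0 mM | 7.50 mM | 0 °C |  | 20 h |

birch run (percent of the starting material charged)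

| time / h | target / % |
|---|---|
| 0.200 | 8.0 |
| 0.667 | 10.7 |
| 1.00 | 9.4 |
| 1.50 | 7.9 |
| 2.50 | 3.4 |
| 3.00 | 3.4 |
| 4.00 | 0.4 |

(readings scatter by 1 percentage point)

- the earlier runs do not show what temperature does; that part of a forecast is a guess

- the flask with the highest amount of target, in percent of the starting material charged ("all alike" if they lie within 1.5 percentage points) (amber / green / blue / red / all alike)
- final target, as a percentage of the starting material charged, in amber
- final target, as a percentage of the starting material charged, in green
- final target, as a percentage of the starting material charged, in blue
- final target, as a percentage of the starting material charged, in red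

Build the flask up one process at a time, and take it as my assumption that each substrate takes one equivalent of coupling partner. With the main step alone, starting material plus coupling partner, you have more coupling partner than starting material, so the charge allows the target 100 %. Add the second substrate, and its claim, once met in full, leaves 3.00 mM, which is 20.0 % of the starting material charged. Add the third substrate, and you reach S = −4.50 mM, the spare coupling partner, meaning the charge minus the claims of second and third substrate. The coupling partner is then the limiting reagent, since less was charged than those two claim. Birch's falling target leads me to assume that those claims are met at the target's expense, so I put the target's share of the end state at zero.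

Birch has the same S, −4.50 mM, and shows the pace. Its target reads 10.7 % at 0.667 h and 0.4 % at 4.00 h, with a scatter of 1 percentage point. Amber, at birch's temperature, runs 5.00 times as long as birch's last reading, which is the factor it has in hand, and green is hotter still, so I expect both near zero. Temperature is a guess here, so borrow the forecast's guessed slowing by a factor of 3.5 for each step down, from amber to red and from red to blue. Red stays within the factor in hand, so it too should be near zero. Blue, two steps down, is slowed by 12.2, which is more than the factor in hand. Its 20 h then corresponds to 1.63 h of birch, and the nearest reading, at 1.50 h, is 7.9 %. My reckoning therefore puts the most target in blue, at about that figure.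

The forecast differs and names green: 47 % there (32 % to 52 %), 41 % in amber (25 % to 50 %), 23 % in red (7 % to 42 %) and 7 % in blue (1 % to 22 %). Its ground concerns the third substrate: “Once it runs out, the target should survive”.

Blue holds the most, 21.0 %, against 2.13 % in red, 0.0119 % in amber and 0 % in green.

    starting material + coupling partner ⇌ target (K = 32.0 /M, k = 0.00420 /M/s, Ea = 49.0 kJ/mol, ΔH = −32.0 kJ/mol)
    second substrate + coupling partner → second product (k = 0.00880 /M/s, Ea = 51.0 kJ/mol)
    third substrate + coupling partner → third product (k = 0.00290 /M/s, Ea = 68.0 kJ/mol)
    2 starting material → homo dimer (k = 3.30 × 10⁻⁴ /M/s, Ea = 54.0 kJ/mol)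
    target ⇌ isomer of the product (K = 14.0, k = 2.50 × 10⁻⁶ /s, Ea = 95.0 kJ/mol, ΔH = −28.0 kJ/mol)
    (constants at 0 °C)

At 20.0 h, blue still has 16.9 % of its coupling partner unbound. With S at −4.50 mM, blue left for 200 h holds 1.21 % target. Blue's neighbour with 72 mM of coupling partner has S = 49.5 mM, which is more than the starting material charged, and at 20.0 h it holds 71.7 % target.

All runs are calculated for an exercise.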